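(All runs are simulated for substances that don't exist; scatter was added.)

The flask is read at 2.0 h, 40.0 min past the last reading of either earlier run, so its target has to be carried forward from those runs.

| flask | substrate | reagent in the second phase | protic impurity | remark | time | volume of the second phase over the first |
|---|---|---|---|---|---|---|
| Sunday's | 0.26 M | 0.37 M | 0.0195 M | run made earlier |  |  |
| Friday's | 0.58 M | 0.37 M | 0.0195 M | run made earlier |  |  |
| flask | 0.39 M | 0.370 M | 0.0195 M |  | 2.0 h | 0.50 |

| run | time / min | target / % | substrate / % |
|---|---|---|---|
| Sunday's | 20.0 | 7 | 92 |
| Sunday's | 40.0 | 19 | 83 |
| Sunday's | 50.0 | 18 | 78 |
| Sunday's | 80.0 | 24 | 74 |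
| Friday's | 20.0 | 13 | 89 |
| Friday's | 40.0 | 16 | 80 |
| Friday's | 50.0 | 17 | 79 |
| Friday's | 80.0 | 18 | 78 |

(scatter of a reading: 1.5 percentage points)

- in the second phase: reagent in the second phase; everything else is in the first
- charges count per volume of the first phase; a concentration in a rate is the amount of a species over the volume of its own phase; every rate counts per litre of the first phase
- the earlier runs hold the two phases in the same ratio of volumes as the flask asked about

* how much target there is at 2.0 h, in percent of the substrate charged
* the change that raises the amount of target at 2.0 h, in percent of the substrate charged most ("none" if none brings more than 2 percentage points) (south-west / north-east / none)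
* amount of target at 2.0 h, in percent of the substrate charged, after north-east

- south-west: doubling the amount of reagent in the second phase, all else as stated
- north-east: doubling the transfer coefficient of the reagent in the second phase, all else as stated

Both runs stall with substrate left, and their percentages stay close although Friday's substrate charge is 2.23 times Sunday's. That is the mark of pseudo-first-order loss of substrate. The quantity to carry is therefore the exposure, the natural logarithm of substrate charged over substrate left. At 50.0 min Sunday's run reads 0.248 and Friday's 0.236, with mean 0.242. At 80.0 min the mean is 0.275.

The mean pace is 0.00484 min⁻¹ up to the first of these times and 0.00110 min⁻¹ between them, slower in the later window; these two windows show a slowing, not where it sets in. Held flat, the exposure leaves 76.0% of the substrate in the flask. The last readings turn 87.1% of lost substrate into target, so the flask holds 20.9% target.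

The weak link is the flat stretch. Continuing the late pace in a straight line gives an exposure of 0.318 and 23.7% target, which is a high-side figure. My reckoning therefore brackets the amount and names no change.

The forecast gives 22%, south-west and 22.5%, reading the stall as a reversible reaction or “something that behaves like one”.

The flask gives 22.9%. The better change is south-west, worth 5.7 percentage points, and north-east leaves 21.8%.

    reagent in the reaction phase ⇌ reagent in the second phase, rate k1*([reagent in the reaction phase] - [reagent in the second phase]/K1) per volume of the first phase (partition coefficient = 0.580, kL = 3.00 × 10⁻⁴ s⁻¹)
    substrate + reagent in the reaction phase → target (k = 9.80 × 10⁻⁴ M⁻¹ s⁻¹)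
    reagent in the reaction phase + target → over-reacted product (k = 0.00120 M⁻¹ s⁻¹)
    reagent in the reaction phase + protic impurity → quenched reagent (k = 0.00220 M⁻¹ s⁻¹)
    2 reagent in the reaction phase → homo dimer (k = 0.00460 M⁻¹ s⁻¹)

At 2.0 h the flask keeps 71.8% of its substrate, an exposure of 0.331, while its reagent in the second phase stands at 1.30% of its own charge and homo dimer at 0.107 M. The flask's slowing comes with hardly any of the reagent left in the second phase. The neighbouring flask, the same charge read at 50 min, takes the exposure 0.242, which leaves 78.5% substrate and makes 18.7% target. That neighbouring flask holds 79.3% substrate and 17.9% target.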